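**Retrosynthetic overview**
1. Target 11 ⇒ C4 ketone 10 (methyl addition from the α-face sets C4) ⇒ exocyclic alkene 8 (ozonolysis).
2. Isopropyl group and 6α-acetate of 8 ⇒ γ-lactone of 4 (reduction, C12 deoxygenation); C6 and C7 are carried over from the starting lactone.
3. Key disconnection: bromo-trans-decalin 4 ⇒ ten-membered (E,E)-diene 2 by a bromonium-triggered transannular cyclization, which closes rings A and B together and sets C1, C5 and C10 in one step.
4. 2 ⇒ (+)-costunolide 1; the usual Robinson-annulation or chiral-pool decalin with late installation of the neopentyl bromide is deliberately not used.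
5. Ring order: the ten-membered carbocycle is bought, rings A and B close simultaneously in step 2, and the lactone ring is opened in step 3.

Assumption: (+)-costunolide, a germacranolide sold by several fine-chemical suppliers, counts as a commercially available starting material; its natural (6R,7S) enantiomer is the one the target requires.

**Route**

Step 1
Reactants: 1 (+)-costunolide
Product: 2 11β,13-dihydrocostunolide
Conditions: NaBH4, MeOH, 0 °C
Reagents that add atoms: none
Why: Conjugate (1,4) hydride reduction of the α-methylene-γ-lactone leaves both trisubstituted ring alkenes untouched, and protonation/equilibration of the lactone enolate in methanol gives the more stable 11βH (11S) epimer with the new methyl trans to C8, a centre that disappears again in step 5.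

Step 2
Reactants: 2 11β,13-dihydrocostunolide
Product: 4 1β-bromo-5α,11βH-eudesm-4(15)-en-12,6α-olide, via C4 eudesmanyl cation 3 (not isolated)
Conditions: TBCO (1.05 equiv), MeNO2, −20 °C, dark
Reagents that add atoms: 2,4,4,6-tetrabromocyclohexa-2,5-dienone, TBCO (O=C1C(Br)=CC(Br)(Br)C=C1Br)
Why: Bromonium-induced transannular cation–olefin cyclization, in which Br+ adds to the more electron-rich 1(10)-alkene (the 4(5)-alkene is deactivated by the allylic lactone oxygen) on its exposed outer face, C5 attacks C10 through the crossed chair–chair conformer held by the trans-lactone (anti addition across an E-alkene, hence equatorial 1β-Br, axial 10β-Me and 5α-H of a trans-decalin, all relative to C6 and C7), and the bulky 2,4,6-tribromophenoxide released from the reagent removes an unhindered C15 proton from the C4 cation to give mainly the exocyclic alkene, with the 3-ene isomer as the expected separable by-product.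

Step 3
Reactants: 4 1β-bromo-5α,11βH-eudesm-4(15)-en-12,6α-olide
Product: 5 (11S)-1β-bromo-5αH-eudesm-4(15)-ene-6α,12-diol
Conditions: LiBH4, THF, 0 °C → rt
Reagents that add atoms: none
Why: Hydride reduction of the γ-lactone to the 1,4-diol with a reagent that neither displaces the hindered secondary bromide (equatorial, next to the quaternary C10) nor touches the alkene, so no stereocentre changes.

Step 4
Reactants: 5 (11S)-1β-bromo-5αH-eudesm-4(15)-ene-6α,12-diol
Product: 7 (11S)-1β-bromo-12-tosyloxy-5αH-eudesm-4(15)-en-6α-yl acetate, via C12 monotosylate 6 (not isolated)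
Conditions: TsCl (1.2 equiv), pyridine, 0 °C; then Ac2O, DMAP (cat.), rt
Reagents that add atoms: p-toluenesulfonyl chloride (Cc1ccc(cc1)S(=O)(=O)Cl); acetic anhydride (CC(=O)OC(C)=O)
Why: Sterically controlled O-sulfonylation of the primary C12 alcohol followed in the same flask by DMAP-catalysed acetylation of the hindered secondary 6α-alcohol, which installs the acetate of the target and blocks cyclic ether formation between O6 and C12, with no stereocentre affected.

Step 5
Reactants: 7 (11S)-1β-bromo-12-tosyloxy-5αH-eudesm-4(15)-en-6α-yl acetate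
Product: 8 1β-bromo-5αH-eudesm-4(15)-en-6α-yl acetate
Conditions: NaBH4, DMSO, 70 °C
Reagents that add atoms: none
Why: SN2 hydride displacement of the primary tosylate by borohydride in a dipolar aprotic solvent turns C12 into a methyl group (C11 stops being a stereocentre and the isopropyl group is complete), while NaBH4 does not reduce the acetate and the C1 bromide cannot undergo SN2 or E2 because it is neopentyl-type and equatorial on a rigid trans-decalin.

Step 6
Reactants: 8 1β-bromo-5αH-eudesm-4(15)-en-6α-yl acetate
Product: 10 1β-bromo-4-oxo-15-nor-5αH-eudesman-6α-yl acetate, via spiro ozonide 9 (not isolated)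
Conditions: O3, CH2Cl2, −78 °C; then Me2S, −78 °C → rt
Reagents that add atoms: ozone ([O-][O+]=O)
Why: Ozonolysis with reductive work-up cleaves the only alkene to the C4 ketone under neutral conditions, so the β-acetoxy ketone does not eliminate and the C5 centre next to the new carbonyl is not epimerized.

Step 7
Reactants: 10 1β-bromo-4-oxo-15-nor-5αH-eudesman-6α-yl acetate
Product: 11 1β-bromo-4β-hydroxy-5αH-eudesman-6α-yl acetate (target)
Conditions: MeLi (1.5 equiv), CeCl3, THF, −78 °C; then aq NH4Cl
Reagents that add atoms: methyllithium ([Li]C)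
Why: 1,2-Addition of the weakly basic organocerium reagent MeCeCl2 (Imamoto conditions) to the ketone outpaces attack on the hindered secondary acetate at −78 °C and avoids enolization and β-elimination, and the methyl enters from the α (equatorial) face because the β (axial) trajectory is blocked by the syn-axial C10 methyl, giving the axial 4β-hydroxyl and equatorial 4α-methyl of the target.

**Compound list**
1 | (+)-costunolide, (6R,7S)-germacra-1(10)E,4E,11(13)-trien-12,6α-olide (trans-fused α-methylene-γ-lactone) | O=C1O[C@@H]2/C=C(C)/CC/C=C(C)/CC[C@H]2C1=C | starting material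
2 | 11β,13-dihydrocostunolide, (6S,7S,11S)-germacra-1(10)E,4E-dien-12,6α-olide (11α-methyl) | O=C1O[C@@H]2/C=C(C)/CC/C=C(C)/CC[C@H]2[C@@H]1C | intermediate
3 | 1β-bromo-5α,11βH-eudesman-12,6α-olid-4-yl cation (tertiary C4 cation, trans-decalin, 10β-methyl) | O=C1O[C@@H]2[C@@H]3[C@@](C)(CC[C@H]2[C@@H]1C)[C@H](Br)CC[C+]3C | intermediate
4 | 1β-bromo-5α,11βH-eudesm-4(15)-en-12,6α-olide (trans-decalin, 10β-methyl, equatorial 1β-Br, exocyclic C4=CH2, trans-fused lactone with O on C6α and C11 on C7β, 11α-methyl) | O=C1O[C@@H]2[C@@H]3[C@@](C)(CC[C@H]2[C@@H]1C)[C@H](Br)CCC3=C | intermediate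
5 | (11S)-1β-bromo-5αH-eudesm-4(15)-ene-6α,12-diol (7β side chain, 10β-methyl) | O[C@@H]1[C@@H]2[C@@](C)(CC[C@H]1[C@@H](CO)C)[C@H](Br)CCC2=C | intermediate
6 | (11S)-1β-bromo-6α-hydroxy-5αH-eudesm-4(15)-en-12-yl p-toluenesulfonate | O[C@@H]1[C@@H]2[C@@](C)(CC[C@H]1[C@@H](COS(=O)(=O)c3ccc(C)cc3)C)[C@H](Br)CCC2=C | intermediate
7 | (11S)-1β-bromo-12-tosyloxy-5αH-eudesm-4(15)-en-6α-yl acetate | CC(=O)O[C@@H]1[C@@H]2[C@@](C)(CC[C@H]1[C@@H](COS(=O)(=O)c3ccc(C)cc3)C)[C@H](Br)CCC2=C | intermediate
8 | 1β-bromo-5αH-eudesm-4(15)-en-6α-yl acetate (7β-isopropyl, 10β-methyl) | CC(=O)O[C@@H]1[C@@H]2[C@@](C)(CC[C@H]1C(C)C)[C@H](Br)CCC2=C | intermediate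
9 | spiro ozonide of 8, a 1,2,4-trioxolane spiro-fused at C4 with C15 as its CH2 (configuration at the spiro carbon not defined) | CC(=O)O[C@@H]1[C@@H]2[C@@](C)(CC[C@H]1C(C)C)[C@H](Br)CCC23OCOO3 | intermediate
10 | 1β-bromo-4-oxo-15-nor-5αH-eudesman-6α-yl acetate | CC(=O)O[C@@H]1[C@@H]2[C@@](C)(CC[C@H]1C(C)C)[C@H](Br)CCC2=O | intermediate
11 | (1R,4S,5S,6S,7S,10R)-1-bromo-4-hydroxyeudesman-6-yl acetate, that is 1β-bromo-4β-hydroxy-4α-methyl-5αH-eudesman-6α-yl acetate (CNP0136555.3) | CC(=O)O[C@@H]1[C@@H]2[C@@](C)(CC[C@H]1C(C)C)[C@H](Br)CC[C@]2(C)O | target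

**Totals**
Total step count: 7. Longest linear sequence: 7 steps (1 → 11). C6 and C7 come from 1; C1, C5 and C10 are set in step 2; C4 is set in step 7.

**Steps most likely to fail, with fallbacks**

Step 2. The ring closure has close analogy in acid- and epoxide-triggered cyclizations of costunolide, but proton loss from the C4 cation may give too much of the 3-ene isomer. The fallback sets out from 2 and comes back at 4, and it separates ring formation from alkene formation. N-Bromosuccinimide in acetone/H2O (4:1) at 0 °C runs the same transannular cyclization but lets water capture the C4 cation anti to the new C5–C10 bond, giving 1β-bromo-4α-hydroxy-5α,11βH-eudesman-12,6α-olide F1. SOCl2 in pyridine/CH2Cl2 at −20 → 0 °C converts this equatorial tertiary alcohol into its 4α-chlorosulfite F2. E2 loss from F2 can only take a C15 hydrogen, because no ring hydrogen is anti-periplanar to an equatorial leaving group, and this returns the exocyclic alkene 4.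

Step 5. Hydride displacement at the β-branched C12 may be slow, and any loss of the acetate would let O6 close a tetrahydrofuran onto C12. The fallback sets out from 4 and comes back at 8, and it removes the C12 oxygen at the aldehyde level instead of by sulfonate displacement. i-Bu2AlH in CH2Cl2 at −78 °C reduces the lactone to the lactol 1β-bromo-6α,12-epoxy-5α,11βH-eudesm-4(15)-en-12-ol F3 (both anomers). TsNHNH2 in MeOH at rt traps its open hydroxy-aldehyde form as (11S)-1β-bromo-6α-hydroxy-5αH-eudesm-4(15)-en-12-al p-toluenesulfonylhydrazone F4. Catecholborane in CHCl3 at 0 °C reduces the C=N bond, and warming with NaOAc·3H2O expels N2 and p-toluenesulfinate to leave the C12 methyl group in 1β-bromo-5αH-eudesm-4(15)-en-6α-ol F5. Ac2O, DMAP and pyridine at rt then give 8.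

Step 7. The addition must beat attack on the acetate and β-elimination of the β-acetoxy ketone, and its face selectivity sets C4. The fallback sets out from 8 and comes back at 11, and it replaces carbonyl addition by C–H hydroxylation. Hydrogen-atom-transfer hydrogenation of the exocyclic alkene (Mn(dpm)3 cat., PhSiH3, t-BuOOH, i-PrOH, rt) tolerates the alkyl bromide and delivers hydrogen axially to the C4 radical, giving the equatorial 4α-methyl compound 1β-bromo-4βH,5αH-eudesman-6α-yl acetate F6. Methyl(trifluoromethyl)dioxirane in CH2Cl2 at −20 → 0 °C then inserts oxygen into the axial tertiary C4–H bond with retention. C5–H, C6–H and C7–H are deactivated by the adjacent acetoxy group, and this site selectivity is established for the bromine-free 6-O-protected dihydrojunenol series; the product is 11.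

**Further compounds**
F1 | step 2 | 1β-bromo-4α-hydroxy-5α,11βH-eudesman-12,6α-olide | O=C1O[C@@H]2[C@@H]3[C@@](C)(CC[C@H]2[C@@H]1C)[C@H](Br)CC[C@@]3(C)O
F2 | step 2 | 4α-chlorosulfite of F1 (sulfur configuration not defined) | O=C1O[C@@H]2[C@@H]3[C@@](C)(CC[C@H]2[C@@H]1C)[C@H](Br)CC[C@@]3(C)OS(Cl)=O
F3 | step 5 | 1β-bromo-6α,12-epoxy-5α,11βH-eudesm-4(15)-en-12-ol (lactol, both anomers) | OC1O[C@@H]2[C@@H]3[C@@](C)(CC[C@H]2[C@@H]1C)[C@H](Br)CCC3=C
F4 | step 5 | (11S)-1β-bromo-6α-hydroxy-5αH-eudesm-4(15)-en-12-al p-toluenesulfonylhydrazone (E) | O[C@@H]1[C@@H]2[C@@](C)(CC[C@H]1[C@@H](/C=N/NS(=O)(=O)c3ccc(C)cc3)C)[C@H](Br)CCC2=C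
F5 | step 5 | 1β-bromo-5αH-eudesm-4(15)-en-6α-ol | O[C@@H]1[C@@H]2[C@@](C)(CC[C@H]1C(C)C)[C@H](Br)CCC2=C
F6 | step 7 | 1β-bromo-4βH,5αH-eudesman-6α-yl acetate (4α-methyl) | CC(=O)O[C@@H]1[C@@H]2[C@@](C)(CC[C@H]1C(C)C)[C@H](Br)CC[C@H]2C
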